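**Retrosynthetic overview**

1. Locants used in the text: C1 = ring carbon bearing the exocyclic CH2; C2; C3=C4; C5 = C(CH3)OH; C6; C7; C8 and C9 = ring-fusion CH (C9 next to C1); C10 = OCH2; O11; C12 = quaternary C–O carbon; C13 = first dienyl carbon; C19 = CH2O-acyl. Late stage: stearate on C19–OH last; dienyl from a C12 ethynyl group (hydrostannation, Stille); C1=CH2 from a C1 ketone; nine-membered ring by ring-closing metathesis at C3=C4 of an allyl ketone.
2. The oxolane (O11, C12, C8, C9, C10) is not closed in its final size. A ketal opened by SnCl4 cyclises (Prins) to a six-membered oxan-4-yl cation (O11, C12, C8, C9, C1, C10); a 1,2-shift of C10 from C1 to C9 then contracts it by one atom, and C1 leaves the ring as the formyl group on C9.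
3. Feature that allows this: C9 carries both the ring OCH2 carbon C10 and the carbonyl-level carbon C1 (later the C=CH2 carbon), so the oxolane is a 3-acyl-oxolane, the product pattern of a pinacol ring contraction; C8 is the far end of the former alkene.
4. The ketal comes from an ynone (C12, C13, C14, C19) and a (Z)-allylic 1,2-diol. The diol is made by Wittig reaction of a phosphonium salt from (S)-linalool (C4 to C8, C5 stereocentre) with (R)-glyceraldehyde acetonide (C9, C1, C10); the C1 stereocentre steers C8 and C12 and is then erased.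
5. Ring order: temporary 1,3-dioxolane, transient oxane, oxolane (key step), then the nine-membered carbocycle.

Key step: step 10

Assumption: (S)-(+)-linalool of high enantiomeric purity, (R)-2,2-dimethyl-1,3-dioxolane-4-carbaldehyde, ethynyl(triisopropyl)silane and (tert-butyldimethylsilyloxy)acetaldehyde are bought as such.
Abbreviations: TBS = tert-butyldimethylsilyl, TIPS = triisopropylsilyl, TES = triethylsilyl.

**Route**

Step 1
Reactants: 1 (S)-(+)-linalool
Product: 2 (3S)-3-(TBS-oxy)-3,7-dimethylocta-1,6-diene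
Conditions: TBSOTf, 2,6-lutidine, CH2Cl2, 0 °C
Reagents that add atoms: tert-butyldimethylsilyl trifluoromethanesulfonate, CC(C)(C)[Si](C)(C)OS(=O)(=O)C(F)(F)F
Why: Silylation with a silyl triflate and a hindered base caps the tertiary allylic alcohol without ionising it and leaves the stereocentre untouched.

Step 2
Reactants: 2 (3S)-3-(TBS-oxy)-3,7-dimethylocta-1,6-diene
Product: 4 (4S)-4-(TBS-oxy)-4-methylhex-5-en-1-ol, via ozonide 3 (not isolated)
Conditions: O3 (1.0 equiv), CH2Cl2, −78 °C; then NaBH4 (excess), MeOH, −78 → 0 °C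
Reagents that add atoms: ozone, [O-][O+]=O
Why: Ozonolysis with reductive work-up; the electron-rich trisubstituted alkene should be cleaved well before the vinyl group, which is deactivated and shielded by the neighbouring silyloxy-bearing quaternary carbon.

Step 3
Reactants: 4 (4S)-4-(TBS-oxy)-4-methylhex-5-en-1-ol
Product: 5 (3S)-3-(TBS-oxy)-6-iodo-3-methylhex-1-ene
Conditions: I2, PPh3, imidazole, CH2Cl2, 0 °C
Reagents that add atoms: iodine, II
Why: Appel-type iodination of an unhindered primary alcohol by SN2 displacement of the alkoxyphosphonium ion.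

Step 4
Reactants: 5 (3S)-3-(TBS-oxy)-6-iodo-3-methylhex-1-ene
Product: 6 [(4S)-4-(TBS-oxy)-4-methylhex-5-en-1-yl]triphenylphosphonium iodide
Conditions: PPh3, MeCN, 80 °C
Reagents that add atoms: triphenylphosphine, c1ccc(cc1)P(c1ccccc1)c1ccccc1
Why: SN2 quaternisation of triphenylphosphine by a primary iodide.

Step 5
Reactants: 6 [(4S)-4-(TBS-oxy)-4-methylhex-5-en-1-yl]triphenylphosphonium iodide; 7 (R)-2,2-dimethyl-1,3-dioxolane-4-carbaldehyde
Product: 9 (4S)-4-[(1Z,5S)-5-(TBS-oxy)-5-methylhepta-1,6-dien-1-yl]-2,2-dimethyl-1,3-dioxolane, via phosphorus ylide 8 (not isolated)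
Conditions: NaN(SiMe3)2, THF, −78 °C; then 7, −78 → 0 °C
Reagents that add atoms: none
Why: Salt-free Wittig olefination of a non-stabilised ylide with an α-alkoxy aldehyde at low temperature should give the (Z)-alkene under kinetic control and keep the aldehyde stereocentre (future C1) intact.

Step 6
Reactants: 9 (4S)-4-[(1Z,5S)-5-(TBS-oxy)-5-methylhepta-1,6-dien-1-yl]-2,2-dimethyl-1,3-dioxolane
Product: 10 (2S,3Z,7S)-7-(TBS-oxy)-7-methylnona-3,8-diene-1,2-diol
Conditions: AcOH/THF/H2O (3:1:1), 40 °C
Reagents that add atoms: none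
Why: Acetal hydrolysis under mild aqueous acid frees the 1,2-diol while the hindered tertiary TBS ether is stable.

Step 7
Reactants: 11 ethynyl(triisopropyl)silane; 12 (tert-butyldimethylsilyloxy)acetaldehyde
Product: 14 racemic 1-(TBS-oxy)-4-(triisopropylsilyl)but-3-yn-2-ol, via lithium acetylide 13 (not isolated)
Conditions: n-BuLi, THF, −78 °C; then 12; then H2O
Reagents that add atoms: none
Why: 1,2-Addition of a lithium acetylide to an aldehyde; the new carbinol centre is oxidised away in the next step.

Step 8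
Reactants: 14 racemic 1-(TBS-oxy)-4-(triisopropylsilyl)but-3-yn-2-ol
Product: 15 1-(TBS-oxy)-4-(triisopropylsilyl)but-3-yn-2-one
Conditions: Dess–Martin periodinane, pyridine, CH2Cl2, 0 → 23 °C
Reagents that add atoms: none
Why: Dess–Martin oxidation of a propargylic alcohol under non-nucleophilic conditions that leave the ynone untouched.

Step 9
Reactants: 10 (2S,3Z,7S)-7-(TBS-oxy)-7-methylnona-3,8-diene-1,2-diol; 15 1-(TBS-oxy)-4-(triisopropylsilyl)but-3-yn-2-one
Product: 16 (4S)-2-[(TBS-oxy)methyl]-4-[(1Z,5S)-5-(TBS-oxy)-5-methylhepta-1,6-dien-1-yl]-2-[(triisopropylsilyl)ethynyl]-1,3-dioxolane (both epimers at the ketal carbon C12)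
Conditions: i-PrOSiMe3 (2.5 equiv), TMSOTf (10 mol %), CH2Cl2, −20 °C
Reagents that add atoms: none
Why: Noyori-type ketalisation (alkoxysilane, catalytic silyl triflate) works on ynones at low temperature, the bulky silyl group blocking conjugate addition; both ketal epimers are usable because C12 becomes planar in step 10.

Step 10
Reactants: 16 ketal (both C12 epimers)
Product: 19 3,4-cis oxolane-3-carbaldehyde (C8 S; C9 R; C12 S; formyl cis to the C8 chain), via oxocarbenium ion 17 (not isolated), via oxan-4-yl cation 18 (not isolated)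
Conditions: SnCl4 (1.5 equiv), CH2Cl2, −78 → −30 °C; then aq. NaHCO3
Reagents that add atoms: none
Why: SnCl4 opens the ketal at the allylic oxygen to the alkynyl-conjugated oxocarbenium ion 17, whose (Z)-alkene closes onto C12 through a chair transition state (6-endo-trig Prins closure, C8–C12 bond) to the six-membered oxan-4-yl cation 18; the tin alkoxide on C1 then drives the 1,2-shift of C10 from C1 to C9 (pinacol shift), which contracts the oxane to the oxolane and turns C1 into the formyl group, so the five-membered ring is made by ring contraction and not by a cyclisation of its own. The closest known reaction type is the Prins cyclisation–pinacol rearrangement of allylic diol acetals to 3-acyl tetrahydrofurans (the 2-oxonia-Cope/aldol alternative ends in the same product). In the chair the (Z)-substituent on C8 is axial, which forces the C1–H bond axial and the C1–O–Sn bond equatorial, so the single C1 stereocentre from glyceraldehyde fixes the face on which C8 and C12 are formed and is then destroyed. At C12 the slim alkynyl group takes the axial site and CH2OTBS the equatorial one, which should place the alkynyl group trans and CH2OTBS cis to the C8 chain, as the target needs. C10 arrives at C9 on the face of the new C8–C12 bond, so C9 should be formed 3,4-cis and is corrected in step 11. The step needs ionisation toward the oxocarbenium ion that keeps O11 and migration of carbon rather than hydride: the other ionisation has only a strained 5-endo path and reverts, carbon migration is the course this reaction class takes with secondary carbinols, and both ketal epimers converge because C12 passes through the planar cation.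

Step 11
Reactants: 19 3,4-cis oxolane-3-carbaldehyde
Product: 20 3,4-trans oxolane-3-carbaldehyde (C8 S; C9 S; C12 S; formyl trans to the C8 chain and cis to the alkynyl group)
Conditions: DBU (0.2 equiv), CH2Cl2, 23 °C
Reagents that add atoms: none
Why: Base-mediated epimerisation through the enol should move the formyl group trans to the C8 chain, the thermodynamically preferred arrangement on the crowded oxolane, so any C9 mixture from step 10 converges on one isomer.

Step 12
Reactants: 20 3,4-trans oxolane-3-carbaldehyde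
Product: 21 homoallylic alcohol at C1 (both carbinol epimers)
Conditions: allylmagnesium bromide, THF, −78 °C; then H2O
Reagents that add atoms: allylmagnesium bromide, C=CC[Mg]Br
Why: Grignard 1,2-addition to the only electrophile present; the carbinol configuration is irrelevant because it is oxidised next.

Step 13
Reactants: 21 homoallylic alcohol at C1
Product: 22 allyl ketone (C1 ketone carrying C2–C3 as an allyl group)
Conditions: Dess–Martin periodinane, pyridine, CH2Cl2, 0 → 23 °C
Reagents that add atoms: none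
Why: Buffered Dess–Martin oxidation should give the β,γ-unsaturated ketone without moving the double bond into conjugation; C9 stays trans, which is also its thermodynamic position.

Step 14
Reactants: 22 allyl ketone
Product: 23 bicyclic ketone (nine-membered ring with C1 ketone and (Z)-C3=C4, trans-fused to the oxolane)
Conditions: second-generation Hoveyda–Grubbs catalyst (10 mol %), 1,4-benzoquinone (20 mol %), toluene (0.001 M), 80 °C
Reagents that add atoms: none
Why: Ring-closing metathesis starts at the allyl group and closes onto the C5 vinyl group, helped by the trans-fused oxolane and the quaternary C5; a nine-membered ring can hold only the (Z)-alkene, the bulky silylalkyne stays out of enyne metathesis, and benzoquinone suppresses double-bond migration.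

Step 15
Reactants: 23 bicyclic ketone
Product: 24 exocyclic methylidene compound (C1=CH2; C9 R)
Conditions: Cp2TiMe2, toluene/THF, 65 °C, dark
Reagents that add atoms: dimethyltitanocene, C[Ti](C)(C1C=CC=C1)C1C=CC=C1
Why: Petasis methylenation through the non-basic titanocene methylidene should convert the hindered ketone without enolising C9 or the doubly activated C2 methylene.

Step 16
Reactants: 24 exocyclic methylidene compound
Product: 25 ethynyl diol (free C19–OH and C5–OH, terminal alkyne on C12)
Conditions: TBAF (6 equiv), THF, 23 → 50 °C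
Reagents that add atoms: none
Why: Fluoride-mediated desilylation cleaves the alkynyl–silicon bond and both silyl ethers; the tertiary ether needs the warming.

Step 17
Reactants: 25 ethynyl diol
Product: 26 (E)-2-(tributylstannyl)vinyl diol (tin on C14)
Conditions: Bu3SnH, PdCl2(PPh3)2 (3 mol %), THF, 0 °C
Reagents that add atoms: tributyltin hydride, CCCC[SnH](CCCC)CCCC
Why: Palladium-catalysed syn-hydrostannation of a terminal alkyne puts tin on the terminal carbon because the propargylic carbon C12 is quaternary, which gives the (E)-vinylstannane and tolerates the free hydroxyl groups and the other alkenes.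

Step 18
Reactants: 26 (E)-2-(tributylstannyl)vinyl diol
Product: 27 dienyl diol ((E)-4-methylpenta-1,3-dienyl group on C12)
Conditions: 1-bromo-2-methylprop-1-ene, Pd(PPh3)4 (5 mol %), CuI, CsF, DMF, 45 °C
Reagents that add atoms: 1-bromo-2-methylprop-1-ene, CC(C)=CBr
Why: Stille coupling proceeds with retention of the alkene geometry and without acid, which the tertiary dienylic ether at C12 would not survive.

Step 19
Reactants: 27 dienyl diol
Product: 28 CNP0274030.1
Conditions: stearoyl chloride (1.05 equiv), pyridine, CH2Cl2, −20 → 0 °C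
Reagents that add atoms: stearoyl chloride, CCCCCCCCCCCCCCCCCC(=O)Cl
Why: Acylation with an acid chloride is selective for the primary C19 alcohol because the tertiary allylic C5 alcohol does not react under these conditions.

**Compound list**

1 | (S)-(+)-linalool, (3S)-3,7-dimethylocta-1,6-dien-3-ol | C=C[C@@](C)(O)CCC=C(C)C | starting material
2 | (3S)-3-(TBS-oxy)-3,7-dimethylocta-1,6-diene | C=C[C@@](C)(O[Si](C)(C)C(C)(C)C)CCC=C(C)C | intermediate
3 | ozonide (1,2,4-trioxolane) of the 6,7-double bond of 2, not isolated | C=C[C@@](C)(O[Si](C)(C)C(C)(C)C)CCC1OOC(C)(C)O1 | intermediate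
4 | (4S)-4-(TBS-oxy)-4-methylhex-5-en-1-ol | C=C[C@@](C)(O[Si](C)(C)C(C)(C)C)CCCO | intermediate
5 | (3S)-3-(TBS-oxy)-6-iodo-3-methylhex-1-ene | C=C[C@@](C)(O[Si](C)(C)C(C)(C)C)CCCI | intermediate
6 | [(4S)-4-(TBS-oxy)-4-methylhex-5-en-1-yl]triphenylphosphonium iodide | C=C[C@@](C)(O[Si](C)(C)C(C)(C)C)CCC[P+](c1ccccc1)(c1ccccc1)c1ccccc1.[I-] | intermediate
7 | (R)-2,2-dimethyl-1,3-dioxolane-4-carbaldehyde | O=C[C@H]1COC(C)(C)O1 | starting material
8 | phosphorus ylide of 6, not isolated | C=C[C@@](C)(O[Si](C)(C)C(C)(C)C)CCC=P(c1ccccc1)(c1ccccc1)c1ccccc1 | intermediate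
9 | (4S)-4-[(1Z,5S)-5-(TBS-oxy)-5-methylhepta-1,6-dien-1-yl]-2,2-dimethyl-1,3-dioxolane | C=C[C@@](C)(O[Si](C)(C)C(C)(C)C)CC/C=C\[C@H]1COC(C)(C)O1 | intermediate
10 | (2S,3Z,7S)-7-(TBS-oxy)-7-methylnona-3,8-diene-1,2-diol | C=C[C@@](C)(O[Si](C)(C)C(C)(C)C)CC/C=C\[C@H](O)CO | intermediate
11 | ethynyl(triisopropyl)silane | C#C[Si](C(C)C)(C(C)C)C(C)C | starting material
12 | (tert-butyldimethylsilyloxy)acetaldehyde | O=CCO[Si](C)(C)C(C)(C)C | starting material
13 | lithium (triisopropylsilyl)acetylide, not isolated | [Li]C#C[Si](C(C)C)(C(C)C)C(C)C | intermediate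
14 | racemic 1-(TBS-oxy)-4-(triisopropylsilyl)but-3-yn-2-ol | CC(C)(C)[Si](C)(C)OCC(O)C#C[Si](C(C)C)(C(C)C)C(C)C | intermediate
15 | 1-(TBS-oxy)-4-(triisopropylsilyl)but-3-yn-2-one | CC(C)(C)[Si](C)(C)OCC(=O)C#C[Si](C(C)C)(C(C)C)C(C)C | intermediate
16 | (4S)-2-[(TBS-oxy)methyl]-4-[(1Z,5S)-5-(TBS-oxy)-5-methylhepta-1,6-dien-1-yl]-2-[(triisopropylsilyl)ethynyl]-1,3-dioxolane, both epimers at the ketal carbon | C=C[C@@](C)(O[Si](C)(C)C(C)(C)C)CC/C=C\[C@H]1COC(CO[Si](C)(C)C(C)(C)C)(C#C[Si](C(C)C)(C(C)C)C(C)C)O1 | intermediate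
17 | ring-opened oxocarbenium ion (C12=O11+; trichlorostannate alkoxide on C1), not isolated | C=C[C@@](C)(O[Si](C)(C)C(C)(C)C)CC/C=C\[C@H](O[Sn-](Cl)(Cl)(Cl)Cl)C[O+]=C(CO[Si](C)(C)C(C)(C)C)C#C[Si](C(C)C)(C(C)C)C(C)C | intermediate
18 | oxan-4-yl cation (six-membered ring O11, C12, C8, C9, C1, C10; cation at C9; tin alkoxide on C1 equatorial; C8 chain and alkynyl group axial), not isolated | C=C[C@@](C)(O[Si](C)(C)C(C)(C)C)CC[C@H]1[CH+][C@H](O[Sn-](Cl)(Cl)(Cl)Cl)CO[C@@]1(C#C[Si](C(C)C)(C(C)C)C(C)C)CO[Si](C)(C)C(C)(C)C | intermediate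
19 | 3,4-cis aldehyde: oxolane with C12 (CH2OTBS, TIPS-ethynyl), C8 ((3S)-3-(TBS-oxy)-3-methylpent-4-enyl, cis to CH2OTBS), C9 (CHO, cis to the C8 chain) | C=C[C@@](C)(O[Si](C)(C)C(C)(C)C)CC[C@H]1[C@@H](C=O)CO[C@@]1(C#C[Si](C(C)C)(C(C)C)C(C)C)CO[Si](C)(C)C(C)(C)C | intermediate
20 | 3,4-trans aldehyde: C9 epimer of 19 (CHO trans to the C8 chain) | C=C[C@@](C)(O[Si](C)(C)C(C)(C)C)CC[C@H]1[C@H](C=O)CO[C@@]1(C#C[Si](C(C)C)(C(C)C)C(C)C)CO[Si](C)(C)C(C)(C)C | intermediate
21 | homoallylic alcohol: C9 carries CH(OH)CH2CH=CH2, both carbinol epimers | C=C[C@@](C)(O[Si](C)(C)C(C)(C)C)CC[C@H]1[C@H](C(O)CC=C)CO[C@@]1(C#C[Si](C(C)C)(C(C)C)C(C)C)CO[Si](C)(C)C(C)(C)C | intermediate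
22 | allyl ketone: C9 carries C(=O)CH2CH=CH2 | C=C[C@@](C)(O[Si](C)(C)C(C)(C)C)CC[C@H]1[C@H](C(=O)CC=C)CO[C@@]1(C#C[Si](C(C)C)(C(C)C)C(C)C)CO[Si](C)(C)C(C)(C)C | intermediate
23 | bicyclic ketone: nine-membered ring (C1 ketone, (Z)-C3=C4, C5 methyl and OTBS) trans-fused at C8–C9 to the oxolane | O=C1C/C=C\[C@@](C)(O[Si](C)(C)C(C)(C)C)CC[C@H]2[C@H]1CO[C@@]2(C#C[Si](C(C)C)(C(C)C)C(C)C)CO[Si](C)(C)C(C)(C)C | intermediate
24 | methylidene compound: as 23 with C1=CH2 | C=C1C/C=C\[C@@](C)(O[Si](C)(C)C(C)(C)C)CC[C@H]2[C@H]1CO[C@@]2(C#C[Si](C(C)C)(C(C)C)C(C)C)CO[Si](C)(C)C(C)(C)C | intermediate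
25 | ethynyl diol: C12 carries C≡CH and CH2OH; C5 carries OH | C=C1C/C=C\[C@@](C)(O)CC[C@H]2[C@H]1CO[C@@]2(C#C)CO | intermediate
26 | (E)-vinylstannane diol: C12 carries (E)-CH=CH–SnBu3 and CH2OH | C=C1C/C=C\[C@@](C)(O)CC[C@H]2[C@H]1CO[C@@]2(/C=C/[Sn](CCCC)(CCCC)CCCC)CO | intermediate
27 | dienyl diol: C12 carries (E)-4-methylpenta-1,3-dienyl and CH2OH | C=C1C/C=C\[C@@](C)(O)CC[C@H]2[C@H]1CO[C@@]2(/C=C/C=C(C)C)CO | intermediate
28 | CNP0274030.1, the C19 stearate of 27 | C=C1C/C=C\[C@@](C)(O)CC[C@H]2[C@H]1CO[C@@]2(/C=C/C=C(C)C)COC(=O)CCCCCCCCCCCCCCCCC | target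

**Step count and risks**

Total step count: 19. Longest linear sequence: 17 (steps 1–6 and 9–19; steps 7 and 8 make the ynone).

Steps most likely to fail:

1. Step 10. The cationic cascade may leak: SnCl4 may ionise the tertiary allylic silyl ether of the side chain, the oxan-4-yl cation may lose a proton or undergo a 1,2-hydride shift before the ring-contracting shift, or control at C12 may be incomplete if the alkynyl group does not hold the axial site. The fallback sets out from 16 and comes back at 19. The cascade is split into two separate operations. SnBr4 in CH2Cl2 at −78 °C with short contact should let bromide capture the oxanyl cation equatorially, and aqueous work-up should give the trans-diequatorial 4-bromo-oxan-3-ol F1, where C12 epimers can be separated. AgOTf with 2,6-di-tert-butylpyridine in CH2Cl2 at −40 °C should then ionise the C9–Br bond with antiperiplanar shift of C10 (silver-promoted semipinacol ring contraction of a halohydrin) and deliver 19 for step 11.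

2. Step 14. The medium-ring closure may lose to intermolecular metathesis, the hindered vinyl group next to the silyloxy-bearing C5 may not be engaged, or the allyl double bond may migrate. The fallback sets out from 21 and comes back at 23; it closes C3=C4 by carbonyl coupling instead. TESOTf and 2,6-lutidine should give the C1 triethylsilyl ether F2. Ozonolysis of both terminal alkenes (O3, CH2Cl2, −78 °C; PPh3) should give the dialdehyde F3. Intramolecular McMurry coupling (TiCl3(DME)1.5, Zn–Cu couple, DME, reflux, slow addition) should give the (Z)-cyclononene silyl ether F4. PPTS in MeOH at 0 °C should remove only the secondary TES group to give the cyclononenol F5, and Dess–Martin oxidation should return 23.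

3. Step 15. The hindered ketone may not react, or it may enolise and shift the C3=C4 double bond into conjugation. The fallback sets out from 20 and comes back at 24; it installs the methylidene carbon before any ketone exists. Ohira–Bestmann homologation (dimethyl (1-diazo-2-oxopropyl)phosphonate, K2CO3, MeOH) should give the terminal alkyne F6. Markovnikov hydroalumination (NiCl2(dppp), i-Bu2AlH, THF) followed by N-bromosuccinimide should give the 2-bromoalkene F7. Stille coupling with allyltributylstannane (Pd(PPh3)4, CuI, DMF) should give the skipped triene F8, and ring-closing metathesis under the conditions of step 14 should give 24.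

**Further compounds**

F1 | step 10 | trans-diequatorial 4-bromo-oxan-3-ol: oxane ring O11, C12, C8, C9 (Br), C1 (OH), C10 with the substituents of 18 | C=C[C@@](C)(O[Si](C)(C)C(C)(C)C)CC[C@H]1[C@@H](Br)[C@H](O)CO[C@@]1(C#C[Si](C(C)C)(C(C)C)C(C)C)CO[Si](C)(C)C(C)(C)C
F2 | step 14 | triethylsilyl ether of 21 | C=C[C@@](C)(O[Si](C)(C)C(C)(C)C)CC[C@H]1[C@H](C(CC=C)O[Si](CC)(CC)CC)CO[C@@]1(C#C[Si](C(C)C)(C(C)C)C(C)C)CO[Si](C)(C)C(C)(C)C
F3 | step 14 | dialdehyde (C3 and C4 as CHO) | O=C[C@@](C)(O[Si](C)(C)C(C)(C)C)CC[C@H]1[C@H](C(CC=O)O[Si](CC)(CC)CC)CO[C@@]1(C#C[Si](C(C)C)(C(C)C)C(C)C)CO[Si](C)(C)C(C)(C)C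
F4 | step 14 | (Z)-cyclononene with C1 triethylsilyl ether | CC[Si](CC)(CC)OC1C/C=C\[C@@](C)(O[Si](C)(C)C(C)(C)C)CC[C@H]2[C@H]1CO[C@@]2(C#C[Si](C(C)C)(C(C)C)C(C)C)CO[Si](C)(C)C(C)(C)C
F5 | step 14 | (Z)-cyclononenol (C1–OH) | OC1C/C=C\[C@@](C)(O[Si](C)(C)C(C)(C)C)CC[C@H]2[C@H]1CO[C@@]2(C#C[Si](C(C)C)(C(C)C)C(C)C)CO[Si](C)(C)C(C)(C)C
F6 | step 15 | terminal alkyne on C9 | C=C[C@@](C)(O[Si](C)(C)C(C)(C)C)CC[C@H]1[C@H](C#C)CO[C@@]1(C#C[Si](C(C)C)(C(C)C)C(C)C)CO[Si](C)(C)C(C)(C)C
F7 | step 15 | 2-bromoalkene on C9 (C1 bears Br and =CH2) | C=C[C@@](C)(O[Si](C)(C)C(C)(C)C)CC[C@H]1[C@H](C(Br)=C)CO[C@@]1(C#C[Si](C(C)C)(C(C)C)C(C)C)CO[Si](C)(C)C(C)(C)C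
F8 | step 15 | skipped triene (C9 carries C(=CH2)CH2CH=CH2) | C=C[C@@](C)(O[Si](C)(C)C(C)(C)C)CC[C@H]1[C@H](C(=C)CC=C)CO[C@@]1(C#C[Si](C(C)C)(C(C)C)C(C)C)CO[Si](C)(C)C(C)(C)C
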